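**Plan** (atom labels are those of the target: ring A = C1, C2, C3, C3a, C7a; ring B = C3a, C4–C7, C7a; side chain C1'–C5')
1. Cuts: the side chain at C2'–C3' (B-alkyl Suzuki–Miyaura) and C1'=C2' (Wittig); ring A at C2–C3 (Dieckmann); ring B at C3a–C4 (Mukaiyama aldol) and C6–C7 (radical Giese addition). What is left is a 3,4-dimethyladipate, i.e. an ozonised cyclohexene.
2. Enabling feature: the adjacent quaternary carbons C1 and C7a of ring A carry cis methyls and one further carbon each (C1', C7). They are the CMe=CMe unit and the two carbonyls of 2,3-dimethylmaleic anhydride, and C2, the C2 carboxyl carbon, C3 and C3a are the four carbons of buta-1,3-diene.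
3. Forward order: Diels–Alder cyclohexene (step 1, opened again in step 9), C7 arm, ring B (step 10), ring A (step 11), removal of the C3 oxygen through the enol triflate, then the side chain.
4. Stereochemistry: cis C1/C7a from the suprafacial cycloaddition; absolute sense from alkaloid-mediated methanolysis of the meso adduct; C2 from hydroxyl-directed hydrogenation; the Z alkene from anti carbomagnesiation of propargyl alcohol.

Key step: step 1

The alkaloid in step 2 is chosen to open the dimethyl-substituted anhydride in the sense that gives 4. The antipodal hemiester would reach the same lactone 6 by reduction of its acid (mixed anhydride, NaBH4) instead of its ester.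

**Route**

Step 1
Reactants: 1 2,3-dimethylmaleic anhydride; 2 buta-1,3-diene
Product: 3 cis-1,2-dimethylcyclohex-4-ene-1,2-dicarboxylic anhydride (meso)
Conditions: 2 (excess), hydroquinone (cat.), PhH, sealed vessel, 190 °C
Reagents that add atoms: none
Why: A concerted, thermally allowed suprafacial [4+2] cycloaddition joins C1–C2 and C7a–C3a (target numbering) between s-cis butadiene and the electron-poor tetrasubstituted alkene of 1. The closest known reactions are the thermal Diels–Alder additions of 2,3-dimethylmaleic anhydride to simple acyclic dienes, which need about 200 °C because both alkene carbons are fully substituted. The cyclohexene ring closes by intermolecular [4+2] annulation with both sigma bonds formed in one transition state, so no separate cyclisation mode has to be chosen. The two new quaternary stereocentres (future C1 and C7a) are set cis by the Z geometry locked in the cyclic anhydride, which a suprafacial addition transfers unchanged. The adduct is meso, so endo/exo and facial selectivity are irrelevant; the only demand is cycloaddition ahead of diene dimerisation or polymerisation, which excess diene, the inhibitor and the symmetrical non-enolisable dienophile should meet.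

Step 2
Reactants: 3 cis-1,2-dimethylcyclohex-4-ene-1,2-dicarboxylic anhydride
Product: 4 (1S,2R)-2-(methoxycarbonyl)-1,2-dimethylcyclohex-4-ene-1-carboxylic acid
Conditions: quinine or quinidine (1.1 equiv, whichever leads to 4), MeOH (3 equiv), toluene, −55 to −20 °C; 2 M HCl wash
Reagents that add atoms: methanol (CO)
Why: Cinchona-alkaloid-mediated desymmetrising methanolysis of a meso cyclic anhydride, in which the alkaloid acts as chiral general base and directs methanol to one of the two enantiotopic carbonyls, fixing the absolute configuration of both quaternary carbons (acid on the future C7a, ester on the future C1) without creating a new stereocentre.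

Step 3
Reactants: 4 (1S,2R)-2-(methoxycarbonyl)-1,2-dimethylcyclohex-4-ene-1-carboxylic acid
Product: 6 (3aR,7aS)-3a,7a-dimethyl-3a,4,7,7a-tetrahydro-2-benzofuran-1(3H)-one, via hydroxy acid 5 (not isolated)
Conditions: LiBEt3H (3.5 equiv), THF, 0 °C to rt; then 2 M HCl, rt
Reagents that add atoms: none
Why: Chemoselective ester reduction, since LiBEt3H first turns the acid into an unreactive carboxylate and then reduces the methyl ester to the primary alkoxide, and the cis γ-hydroxy acid lactonises on acidification, leaving the future C1' at the alcohol level and the future C7 as a carbonyl.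

Step 4
Reactants: 6 (3aR,7aS)-3a,7a-dimethyl-3a,4,7,7a-tetrahydro-2-benzofuran-1(3H)-one
Product: 7 2-[(1S,6R)-6-(hydroxymethyl)-1,6-dimethylcyclohex-3-en-1-yl]propan-2-ol
Conditions: MeLi (4 equiv), Et2O/THF, −78 °C to rt; aq. NH4Cl
Reagents that add atoms: methyllithium ([Li]C)
Why: Double addition of methyllithium to the lactone carbonyl (through the ring-opened methyl ketone) installs both C7 methyl groups as a tertiary carbinol and releases the C1' hydroxyl.

Step 5
Reactants: 7 2-[(1S,6R)-6-(hydroxymethyl)-1,6-dimethylcyclohex-3-en-1-yl]propan-2-ol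
Product: 8 2-[(1S,6R)-6-{[tert-butyl(diphenyl)silyl]oxymethyl}-1,6-dimethylcyclohex-3-en-1-yl]propan-2-ol
Conditions: TBDPSCl, imidazole, DMF, rt
Reagents that add atoms: tert-butyl(chloro)diphenylsilane (CC(C)(C)[Si](Cl)(c1ccccc1)c1ccccc1)
Why: Silyl ether formation in which the primary hydroxyl reacts while the tertiary carbinol next to a quaternary carbon is too hindered for the bulky chlorosilane.

Step 6
Reactants: 8 2-[(1S,6R)-6-{[tert-butyl(diphenyl)silyl]oxymethyl}-1,6-dimethylcyclohex-3-en-1-yl]propan-2-ol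
Product: 9 tert-butyl{[1,6-dimethyl-6-(prop-1-en-2-yl)cyclohex-3-en-1-yl]methoxy}diphenylsilane (ring stereocentres as in 8)
Conditions: Burgess reagent, toluene, 50 °C
Reagents that add atoms: none
Why: Burgess dehydration (syn elimination through the sulfamate ester) under neutral conditions, in which only the two methyl groups offer β-hydrogens, so the isopropenyl group is the sole alkene that can form.

Step 7
Reactants: 9 tert-butyl{[1,6-dimethyl-6-(prop-1-en-2-yl)cyclohex-3-en-1-yl]methoxy}diphenylsilane; 10 acrolein (prop-2-enal)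
Product: 11 4-(6-{[tert-butyl(diphenyl)silyl]oxymethyl}-1,6-dimethylcyclohex-3-en-1-yl)-4-methylpentanal (ring stereocentres as in 8)
Conditions: Fe(acac)3 (30 mol%), PhSiH3 (2.5 equiv), 10 (3 equiv), EtOH/(CH2OH)2, 60 °C
Reagents that add atoms: none
Why: Metal-hydride hydrogen-atom-transfer Giese addition, in which an iron hydride formed from Fe(acac)3 and PhSiH3 transfers a hydrogen atom to the CH2 terminus of the 1,1-disubstituted alkene, the tertiary C7 radical adds to the β-carbon of acrolein and the α-formyl radical is reduced and protonated, while the 1,2-disubstituted ring alkene is a far poorer hydrogen-atom acceptor and the new quaternary C7 is not stereogenic.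

Step 8
Reactants: 11 4-(6-{[tert-butyl(diphenyl)silyl]oxymethyl}-1,6-dimethylcyclohex-3-en-1-yl)-4-methylpentanal
Product: 12 tert-butyl{[6-(5,5-dimethoxy-2-methylpentan-2-yl)-1,6-dimethylcyclohex-3-en-1-yl]methoxy}diphenylsilane (ring stereocentres as in 8)
Conditions: HC(OMe)3, PPTS (cat.), MeOH, rt
Reagents that add atoms: trimethyl orthoformate (COC(OC)OC); methanol (CO)
Why: Acid-catalysed acetalisation with orthoformate as water scavenger masks the aldehyde (future C4) against ozone, hydroxide and LDA, and the TBDPS ether tolerates PPTS.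

Step 9
Reactants: 12 tert-butyl{[6-(5,5-dimethoxy-2-methylpentan-2-yl)-1,6-dimethylcyclohex-3-en-1-yl]methoxy}diphenylsilane
Product: 13 dimethyl 3-{[tert-butyl(diphenyl)silyl]oxymethyl}-4-(5,5-dimethoxy-2-methylpentan-2-yl)-3,4-dimethylhexanedioate (C3 and C4 are the future C1 and C7a)
Conditions: O3, NaOH (2.5 M in MeOH), CH2Cl2, −78 °C, stopped at the indicator end point
Reagents that add atoms: ozone ([O-][O+]=O); methanol (CO)
Why: Ozonolysis in methanolic NaOH converts each alkene carbon directly into a methyl ester, opening the cyclohexene to the adipate whose CH2CO2Me arms are C2 plus its carboxyl (on C1) and C3a plus C3 (on C7a), while the acetal and silyl ether are stable to base.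

Step 10
Reactants: 13 dimethyl 3-{[tert-butyl(diphenyl)silyl]oxymethyl}-4-(5,5-dimethoxy-2-methylpentan-2-yl)-3,4-dimethylhexanedioate
Product: 15 methyl 6-(1-{[tert-butyl(diphenyl)silyl]oxy}-4-methoxy-2-methyl-4-oxobutan-2-yl)-2-methoxy-5,5,6-trimethylcyclohexane-1-carboxylate (diastereomer mixture at C3a and C4), via bis(ketene silyl acetal) 14 (not isolated)
Conditions: LDA (2.4 equiv), TMSCl (3 equiv), THF, −78 °C; then TMSOTf (10 mol%), CH2Cl2, −78 °C; aq. NaHCO3
Reagents that add atoms: none
Why: Intramolecular Mukaiyama aldol addition to an acetal, in which both ester arms become ketene silyl acetals, TMSOTf ionises the dimethyl acetal and the oxocarbenium ion is captured by the arm on C7a because only that arm closes a six-membered ring (the arm on C1 would close a seven-membered one), forming C3a–C4; the two new stereocentres are erased in step 11 and the unreacted ketene acetal reverts to the ester on work-up.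

Step 11
Reactants: 15 methyl 6-(1-{[tert-butyl(diphenyl)silyl]oxy}-4-methoxy-2-methyl-4-oxobutan-2-yl)-2-methoxy-5,5,6-trimethylcyclohexane-1-carboxylate
Product: 17 methyl 1-{[tert-butyl(diphenyl)silyl]oxymethyl}-1,7,7,7a-tetramethyl-3-oxo-2,3,5,6,7,7a-hexahydro-1H-indene-2-carboxylate (C1 and C7a as in 31; C2 epimerisable), via methoxy keto ester 16 (not isolated)
Conditions: t-BuOK (2.5 equiv), THF, 0 °C to rt; AcOH; then TsOH·H2O (cat.), toluene, 60 °C
Reagents that add atoms: none
Why: Dieckmann condensation in which, with ring B closed, only the enolate of the CH2CO2Me arm on C1 leads to a β-keto ester that persists as its enolate (acylation at C3a would give a quaternary, non-enolisable and reversibly formed product), so C2 attacks the C3 ester carbonyl and closes ring A, and acid then eliminates methanol from the β-methoxy ketone to the C3a=C4 enone.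

Step 12
Reactants: 17 methyl 1-{[tert-butyl(diphenyl)silyl]oxymethyl}-1,7,7,7a-tetramethyl-3-oxo-2,3,5,6,7,7a-hexahydro-1H-indene-2-carboxylate
Product: 18 methyl 1-{[tert-butyl(diphenyl)silyl]oxymethyl}-1,7,7,7a-tetramethyl-3-{[(trifluoromethyl)sulfonyl]oxy}-5,6,7,7a-tetrahydro-1H-indene-2-carboxylate (C1 and C7a as in 31)
Conditions: NaH, THF, 0 °C; PhNTf2, 0 °C to rt
Reagents that add atoms: N-phenylbis(trifluoromethanesulfonimide) (O=S(=O)(N(c1ccccc1)S(=O)(=O)C(F)(F)F)C(F)(F)F)
Why: O-Sulfonylation of the sodium enolate of the β-keto ester gives the enol triflate, the standard handle for reductive removal of a β-keto ester oxygen.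

Step 13
Reactants: 18 methyl 1-{[tert-butyl(diphenyl)silyl]oxymethyl}-1,7,7,7a-tetramethyl-3-{[(trifluoromethyl)sulfonyl]oxy}-5,6,7,7a-tetrahydro-1H-indene-2-carboxylate
Product: 19 methyl 1-{[tert-butyl(diphenyl)silyl]oxymethyl}-1,7,7,7a-tetramethyl-5,6,7,7a-tetrahydro-1H-indene-2-carboxylate (C1 and C7a as in 31)
Conditions: Pd(OAc)2 (5 mol%), PPh3 (10 mol%), HCO2H, Et3N, DMF, 60 °C
Reagents that add atoms: none
Why: Palladium-catalysed formate reduction of an enol triflate (oxidative addition, exchange to the formate, loss of CO2, C–H reductive elimination) replaces the C3 triflate by hydrogen and leaves both alkenes in place, giving the 2,4-dienoate that spans rings A and B.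

Step 14
Reactants: 19 methyl 1-{[tert-butyl(diphenyl)silyl]oxymethyl}-1,7,7,7a-tetramethyl-5,6,7,7a-tetrahydro-1H-indene-2-carboxylate
Product: 20 methyl 1-(hydroxymethyl)-1,7,7,7a-tetramethyl-5,6,7,7a-tetrahydro-1H-indene-2-carboxylate (C1 and C7a as in 31)
Conditions: HF·pyridine, pyridine, THF, 0 °C to rt
Reagents that add atoms: none
Why: Fluoride-mediated Si–O cleavage under buffered, non-basic conditions frees the C1' hydroxyl without inviting transesterification onto the neighbouring conjugated ester.

Step 15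
Reactants: 20 methyl 1-(hydroxymethyl)-1,7,7,7a-tetramethyl-5,6,7,7a-tetrahydro-1H-indene-2-carboxylate
Product: 21 methyl (1R,2S,7aS)-1-(hydroxymethyl)-1,7,7,7a-tetramethyl-2,3,5,6,7,7a-hexahydro-1H-indene-2-carboxylate
Conditions: [Rh(nbd)(dppb)]BF4 (5 mol%), H2 (60 atm), CH2Cl2, rt
Reagents that add atoms: none
Why: Hydroxyl-directed homogeneous hydrogenation, in which the homoallylic C1' hydroxyl and the C2=C3 alkene chelate the cationic rhodium centre so that both hydrogens arrive on the face bearing CH2OH, placing H-2 cis to CH2OH and the ester cis to the C1 and C7a methyls as in the target, while the C3a=C4 alkene cannot chelate in the s-trans diene and is not reduced by this catalyst class without a directing group.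

Step 16
Reactants: 21 methyl (1R,2S,7aS)-1-(hydroxymethyl)-1,7,7,7a-tetramethyl-2,3,5,6,7,7a-hexahydro-1H-indene-2-carboxylate
Product: 22 methyl (1R,2S,7aS)-1-formyl-1,7,7,7a-tetramethyl-2,3,5,6,7,7a-hexahydro-1H-indene-2-carboxylate
Conditions: Dess–Martin periodinane, CH2Cl2, 0 °C to rt
Reagents that add atoms: none
Why: Dess–Martin oxidation of the neopentyl primary alcohol gives the non-enolisable aldehyde under neutral conditions that leave C2 and the ring alkene untouched.

Step 17
Reactants: 22 methyl (1R,2S,7aS)-1-formyl-1,7,7,7a-tetramethyl-2,3,5,6,7,7a-hexahydro-1H-indene-2-carboxylate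
Product: 23 methyl (1R,2S,7aS)-1-ethenyl-1,7,7,7a-tetramethyl-2,3,5,6,7,7a-hexahydro-1H-indene-2-carboxylate
Conditions: Ph3PCH3Br, KHMDS, THF, −78 to 0 °C
Reagents that add atoms: methyltriphenylphosphonium bromide (C[P+](c1ccccc1)(c1ccccc1)c1ccccc1.[Br-])
Why: Wittig methylenation of the hindered but non-enolisable aldehyde at low temperature turns C1' into the vinyl group (C1'=C2') faster than the ylide can deprotonate the hindered C2–H.

Step 18
Reactants: 24 prop-2-yn-1-ol
Product: 26 (Z)-3-iodo-2-methylprop-2-en-1-ol, via alkenylmagnesium alkoxide 25 (not isolated)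
Conditions: MeMgBr (2.5 equiv), CuI (10 mol%), THF, −10 °C to rt; then I2, −78 to 0 °C
Reagents that add atoms: methylmagnesium bromide (C[Mg]Br); iodine (II)
Why: Copper-catalysed carbomagnesiation of the propargylic alkoxide adds methyl and magnesium anti across the alkyne (magnesium held by the alkoxide), and iodinolysis with retention gives the iodoalkene with iodine and CH2OH cis, the geometry needed for C3'=C4'.

Step 19
Reactants: 23 methyl (1R,2S,7aS)-1-ethenyl-1,7,7,7a-tetramethyl-2,3,5,6,7,7a-hexahydro-1H-indene-2-carboxylate; 26 (Z)-3-iodo-2-methylprop-2-en-1-ol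
Product: 28 methyl (1R,2S,7aS)-1-[(3Z)-5-hydroxy-4-methylpent-3-en-1-yl]-1,7,7,7a-tetramethyl-2,3,5,6,7,7a-hexahydro-1H-indene-2-carboxylate, via alkylborane 27 (not isolated)
Conditions: 9-BBN-H, THF, rt to 50 °C; then 26, PdCl2(dppf) (5 mol%), AsPh3, Cs2CO3, DMF/H2O, rt
Reagents that add atoms: none
Why: Anti-Markovnikov hydroboration of the monosubstituted alkene with 9-BBN (the trisubstituted ring alkene and the ester are inert) followed by B-alkyl Suzuki–Miyaura coupling with the iodoalkene, which forms C2'–C3' with retention of the Z geometry.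

Step 20
Reactants: 28 methyl (1R,2S,7aS)-1-[(3Z)-5-hydroxy-4-methylpent-3-en-1-yl]-1,7,7,7a-tetramethyl-2,3,5,6,7,7a-hexahydro-1H-indene-2-carboxylate
Product: 29 (1R,2S,7aS)-1-[(3Z)-5-hydroxy-4-methylpent-3-en-1-yl]-1,7,7,7a-tetramethyl-2,3,5,6,7,7a-hexahydro-1H-indene-2-carboxylic acid
Conditions: LiOH, THF/MeOH/H2O, 50 °C; then 1 M HCl to pH 3
Reagents that add atoms: lithium hydroxide ([Li+].[OH-])
Why: Saponification of the methyl ester, after which the carboxylate can no longer epimerise, and any equilibration at C2 before hydrolysis should favour the same arrangement with the carboxyl trans to the larger C1 substituent.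

Step 21
Reactants: 29 (1R,2S,7aS)-1-[(3Z)-5-hydroxy-4-methylpent-3-en-1-yl]-1,7,7,7a-tetramethyl-2,3,5,6,7,7a-hexahydro-1H-indene-2-carboxylic acid
Product: 31 (1R,2S,7aS)-1-[(3Z)-5-acetoxy-4-methylpent-3-en-1-yl]-1,7,7,7a-tetramethyl-2,3,5,6,7,7a-hexahydro-1H-indene-2-carboxylic acid (CNP0289983.1), via mixed anhydride 30 (not isolated)
Conditions: Ac2O, pyridine, DMAP (cat.), CH2Cl2, rt; then H2O/THF, rt
Reagents that add atoms: acetic anhydride (CC(=O)OC(C)=O)
Why: Acylation of the primary allylic alcohol with acetic anhydride, the mixed anhydride formed at the hindered acid being hydrolysed back to the carboxylic acid in the aqueous stage so that the acetate is the only ester in the product.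

**Compound list**

1 | 2,3-dimethylmaleic anhydride | CC1=C(C)C(=O)OC1=O | starting material
2 | buta-1,3-diene | C=CC=C | starting material
3 | cis-1,2-dimethylcyclohex-4-ene-1,2-dicarboxylic anhydride, meso, (3aR,7aS)-3a,7a-dimethyl-3a,4,7,7a-tetrahydro-2-benzofuran-1,3-dione | C[C@]12CC=CC[C@@]1(C)C(=O)OC2=O | intermediate
4 | (1S,2R)-2-(methoxycarbonyl)-1,2-dimethylcyclohex-4-ene-1-carboxylic acid (acid on future C7a, ester on future C1) | C[C@]1(C(=O)O)CC=CC[C@@]1(C)C(=O)OC | intermediate
5 | (1S,2R)-2-(hydroxymethyl)-1,2-dimethylcyclohex-4-ene-1-carboxylic acid | C[C@]1(C(=O)O)CC=CC[C@@]1(C)CO | intermediate (not isolated)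
6 | (3aR,7aS)-3a,7a-dimethyl-3a,4,7,7a-tetrahydro-2-benzofuran-1(3H)-one, cis-fused lactone | C[C@]12CC=CC[C@@]1(C)COC2=O | intermediate
7 | 2-[(1S,6R)-6-(hydroxymethyl)-1,6-dimethylcyclohex-3-en-1-yl]propan-2-ol | C[C@]1(C(C)(C)O)CC=CC[C@@]1(C)CO | intermediate
8 | 2-[(1S,6R)-6-{[tert-butyl(diphenyl)silyl]oxymethyl}-1,6-dimethylcyclohex-3-en-1-yl]propan-2-ol | C[C@]1(C(C)(C)O)CC=CC[C@@]1(C)CO[Si](c2ccccc2)(c2ccccc2)C(C)(C)C | intermediate
9 | tert-butyl{[1,6-dimethyl-6-(prop-1-en-2-yl)cyclohex-3-en-1-yl]methoxy}diphenylsilane, cis methyls, ring stereocentres as in 8 | C[C@]1(C(C)=C)CC=CC[C@@]1(C)CO[Si](c2ccccc2)(c2ccccc2)C(C)(C)C | intermediate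
10 | acrolein (prop-2-enal) | C=CC=O | starting material
11 | 4-(6-{[tert-butyl(diphenyl)silyl]oxymethyl}-1,6-dimethylcyclohex-3-en-1-yl)-4-methylpentanal, ring stereocentres as in 8 | C[C@]1(C(C)(C)CCC=O)CC=CC[C@@]1(C)CO[Si](c2ccccc2)(c2ccccc2)C(C)(C)C | intermediate
12 | tert-butyl{[6-(5,5-dimethoxy-2-methylpentan-2-yl)-1,6-dimethylcyclohex-3-en-1-yl]methoxy}diphenylsilane, ring stereocentres as in 8 | C[C@]1(C(C)(C)CCC(OC)OC)CC=CC[C@@]1(C)CO[Si](c2ccccc2)(c2ccccc2)C(C)(C)C | intermediate
13 | dimethyl 3-{[tert-butyl(diphenyl)silyl]oxymethyl}-4-(5,5-dimethoxy-2-methylpentan-2-yl)-3,4-dimethylhexanedioate, C3 and C4 (future C1 and C7a) as in 31 | COC(=O)C[C@](C)(C(C)(C)CCC(OC)OC)[C@@](C)(CC(=O)OC)CO[Si](c1ccccc1)(c1ccccc1)C(C)(C)C | intermediate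
14 | bis(trimethylsilyl ketene acetal) of 13, enol ether geometry undefined | COC(O[Si](C)(C)C)=C[C@](C)(C(C)(C)CCC(OC)OC)[C@@](C)(C=C(OC)O[Si](C)(C)C)CO[Si](c1ccccc1)(c1ccccc1)C(C)(C)C | intermediate (not isolated)
15 | methyl 6-(1-{[tert-butyl(diphenyl)silyl]oxy}-4-methoxy-2-methyl-4-oxobutan-2-yl)-2-methoxy-5,5,6-trimethylcyclohexane-1-carboxylate, quaternary centres as in 31, mixture at C3a and C4 | COC(=O)C1C(OC)CCC(C)(C)[C@]1(C)[C@@](C)(CC(=O)OC)CO[Si](c1ccccc1)(c1ccccc1)C(C)(C)C | intermediate
16 | methyl 1-{[tert-butyl(diphenyl)silyl]oxymethyl}-4-methoxy-1,7,7,7a-tetramethyl-3-oxooctahydro-1H-indene-2-carboxylate, C1 and C7a as in 31, other centres mixed | COC(=O)C1C(=O)C2C(OC)CCC(C)(C)[C@]2(C)[C@]1(C)CO[Si](c1ccccc1)(c1ccccc1)C(C)(C)C | intermediate (not isolated)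
17 | methyl 1-{[tert-butyl(diphenyl)silyl]oxymethyl}-1,7,7,7a-tetramethyl-3-oxo-2,3,5,6,7,7a-hexahydro-1H-indene-2-carboxylate, C1 and C7a as in 31, C2 epimerisable | COC(=O)C1C(=O)C2=CCCC(C)(C)[C@]2(C)[C@]1(C)CO[Si](c1ccccc1)(c1ccccc1)C(C)(C)C | intermediate
18 | methyl 1-{[tert-butyl(diphenyl)silyl]oxymethyl}-1,7,7,7a-tetramethyl-3-{[(trifluoromethyl)sulfonyl]oxy}-5,6,7,7a-tetrahydro-1H-indene-2-carboxylate, C1 and C7a as in 31 | COC(=O)C1=C(OS(=O)(=O)C(F)(F)F)C2=CCCC(C)(C)[C@]2(C)[C@]1(C)CO[Si](c1ccccc1)(c1ccccc1)C(C)(C)C | intermediate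
19 | methyl 1-{[tert-butyl(diphenyl)silyl]oxymethyl}-1,7,7,7a-tetramethyl-5,6,7,7a-tetrahydro-1H-indene-2-carboxylate, C1 and C7a as in 31 | COC(=O)C1=CC2=CCCC(C)(C)[C@]2(C)[C@]1(C)CO[Si](c1ccccc1)(c1ccccc1)C(C)(C)C | intermediate
20 | methyl 1-(hydroxymethyl)-1,7,7,7a-tetramethyl-5,6,7,7a-tetrahydro-1H-indene-2-carboxylate, C1 and C7a as in 31 | COC(=O)C1=CC2=CCCC(C)(C)[C@]2(C)[C@]1(C)CO | intermediate
21 | methyl (1R,2S,7aS)-1-(hydroxymethyl)-1,7,7,7a-tetramethyl-2,3,5,6,7,7a-hexahydro-1H-indene-2-carboxylate, ester cis to both ring methyls | COC(=O)[C@H]1CC2=CCCC(C)(C)[C@]2(C)[C@]1(C)CO | intermediate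
22 | methyl (1R,2S,7aS)-1-formyl-1,7,7,7a-tetramethyl-2,3,5,6,7,7a-hexahydro-1H-indene-2-carboxylate | COC(=O)[C@H]1CC2=CCCC(C)(C)[C@]2(C)[C@]1(C)C=O | intermediate
23 | methyl (1R,2S,7aS)-1-ethenyl-1,7,7,7a-tetramethyl-2,3,5,6,7,7a-hexahydro-1H-indene-2-carboxylate | COC(=O)[C@H]1CC2=CCCC(C)(C)[C@]2(C)[C@]1(C)C=C | intermediate
24 | prop-2-yn-1-ol (propargyl alcohol) | C#CCO | starting material
25 | bromomagnesium (Z)-3-(bromomagnesio)-2-methylprop-2-en-1-olate | Br[Mg]/C=C(C)\CO[Mg]Br | intermediate (not isolated)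
26 | (Z)-3-iodo-2-methylprop-2-en-1-ol | OC/C(C)=C\I | intermediate
27 | methyl (1R,2S,7aS)-1-[2-(9-borabicyclo[3.3.1]nonan-9-yl)ethyl]-1,7,7,7a-tetramethyl-2,3,5,6,7,7a-hexahydro-1H-indene-2-carboxylate | COC(=O)[C@H]1CC2=CCCC(C)(C)[C@]2(C)[C@]1(C)CCB1C2CCCC1CCC2 | intermediate (not isolated)
28 | methyl (1R,2S,7aS)-1-[(3Z)-5-hydroxy-4-methylpent-3-en-1-yl]-1,7,7,7a-tetramethyl-2,3,5,6,7,7a-hexahydro-1H-indene-2-carboxylate | COC(=O)[C@H]1CC2=CCCC(C)(C)[C@]2(C)[C@]1(C)CC/C=C(C)\CO | intermediate
29 | (1R,2S,7aS)-1-[(3Z)-5-hydroxy-4-methylpent-3-en-1-yl]-1,7,7,7a-tetramethyl-2,3,5,6,7,7a-hexahydro-1H-indene-2-carboxylic acid | OC(=O)[C@H]1CC2=CCCC(C)(C)[C@]2(C)[C@]1(C)CC/C=C(C)\CO | intermediate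
30 | acetic (1R,2S,7aS)-1-[(3Z)-5-acetoxy-4-methylpent-3-en-1-yl]-1,7,7,7a-tetramethyl-2,3,5,6,7,7a-hexahydro-1H-indene-2-carboxylic anhydride | CC(=O)OC/C(C)=C\CC[C@]1(C)[C@@H](C(=O)OC(C)=O)CC2=CCCC(C)(C)[C@@]21C | intermediate (not isolated)
31 | (1R,2S,7aS)-1-[(3Z)-5-acetoxy-4-methylpent-3-en-1-yl]-1,7,7,7a-tetramethyl-2,3,5,6,7,7a-hexahydro-1H-indene-2-carboxylic acid (CNP0289983.1) | CC(=O)OC/C(C)=C\CC[C@]1(C)[C@@H](C(=O)O)CC2=CCCC(C)(C)[C@@]21C | target

**Count**

Total step count: 21. Longest linear sequence: 20 steps (steps 1–17 and 19–21); step 18 prepares the coupling partner 26 from 24.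

**Steps most likely to fail**

Step 15 (directed hydrogenation). The catalyst may not discriminate between the two trisubstituted alkenes of the diene, so that C3a=C4 is saturated or migrates, or hydrogen may be delivered without full hydroxyl direction. The fallback sets out from silyl ether 19. A copper hydride, [(Ph3P)CuH]6 in toluene/t-BuOH, reduces the dienoate in the 1,4 sense (hydride to C3, γ,δ-alkene kept) and should give the saturated silyl ether ester as a C2 epimer mixture F1. NaOMe in MeOH then equilibrates C2 towards the ester trans to the bulky silyloxymethyl group, giving the (2S) silyl ether ester F2 after separation. HF·pyridine removes the silyl group and the route is rejoined at 21.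

Step 2 (desymmetrisation). Methanolysis at the two neopentyl-type carbonyls may be slow and poorly discriminating, which would give material of low enantiomeric purity. The fallback sets out from 3. NaBH4 in THF followed by acid reduces one carbonyl and gives the racemic cis-lactone F3. Me3Al and (S)-1-phenylethylamine in CH2Cl2 open it to two diastereomeric hydroxy amides, of which the hydroxy amide F4 with the ring configuration of 6 is separated by crystallisation or chromatography. Heating F4 with aqueous H2SO4 in dioxane relactonises it and the route is rejoined at 6.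

Step 7 (Giese addition). The enal may be consumed by polymerisation or hydrosilylation under the iron–silane conditions before the hindered tertiary radical is captured. The fallback sets out from 9 and brings in the three carbons at the nitrile oxidation level. Acrylonitrile with Fe(acac)3 and PhSiH3 in EtOH/(CH2OH)2 should give the nitrile F5, and i-Bu2AlH in toluene at −78 °C followed by aqueous acid reduces the nitrile to the aldehyde, rejoining the route at 11.

**Further compounds**

F1 | step 15 | methyl 1-{[tert-butyl(diphenyl)silyl]oxymethyl}-1,7,7,7a-tetramethyl-2,3,5,6,7,7a-hexahydro-1H-indene-2-carboxylate, mixture of C2 epimers | COC(=O)C1CC2=CCCC(C)(C)[C@]2(C)[C@]1(C)CO[Si](c1ccccc1)(c1ccccc1)C(C)(C)C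
F2 | step 15 | methyl (1R,2S,7aS)-1-{[tert-butyl(diphenyl)silyl]oxymethyl}-1,7,7,7a-tetramethyl-2,3,5,6,7,7a-hexahydro-1H-indene-2-carboxylate | COC(=O)[C@H]1CC2=CCCC(C)(C)[C@]2(C)[C@]1(C)CO[Si](c1ccccc1)(c1ccccc1)C(C)(C)C
F3 | step 2 | racemic cis-3a,7a-dimethyl-3a,4,7,7a-tetrahydro-2-benzofuran-1(3H)-one | C[C@]12CC=CC[C@@]1(C)COC2=O.C[C@@]12CC=CC[C@]1(C)COC2=O
F4 | step 2 | (1S,2R)-2-(hydroxymethyl)-1,2-dimethyl-N-[(1S)-1-phenylethyl]cyclohex-4-ene-1-carboxamide | C[C@]1(C(=O)N[C@@H](C)c2ccccc2)CC=CC[C@@]1(C)CO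
F5 | step 7 | 4-(6-{[tert-butyl(diphenyl)silyl]oxymethyl}-1,6-dimethylcyclohex-3-en-1-yl)-4-methylpentanenitrile, ring stereocentres as in 8 | C[C@]1(C(C)(C)CCC#N)CC=CC[C@@]1(C)CO[Si](c2ccccc2)(c2ccccc2)C(C)(C)C
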